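The route rests on disconnecting the C4=C5 double bond of the cyclohexenone ring (C1–C6). It is the only alkene in the target and lies between the C3 carbinol and the C6 carbonyl, so ring-closing metathesis of an acyclic vinyl ketone forms this bond and the carbocycle in one operation after all three stereocentres are set. The precursor carries C2 and C3 as the trans-dioxolane inherited from D-tartrate, a vinyl group on C3, and a tertiary C1 carbinol made by Felkin–Anh addition of lithiated methoxyallene. Its C7 oxygen stays a 4-methoxybenzyl (PMB) ether until after ring closure, so that no free C7 hydroxyl can add to the acyclic enone.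

Key step: step 7

Remark: zeylenone numbering is used throughout (C1 tertiary carbinol, C2 and C3 oxygenated methines, C4=C5, C6 carbonyl, C7 exocyclic CH2O); (tributylstannyl)methanol and methoxyallene are taken as purchasable.

Step 1
Reactants: 1 dimethyl 2,3-O-isopropylidene-D-tartrate
Product: 3 methyl (4S,5R)-2,2-dimethyl-5-vinyl-1,3-dioxolane-4-carboxylate, via aldehyde ester 2 (not isolated)
Conditions: i-Bu2AlH (1.05 equiv), toluene, −78 °C; then Ph3P=CH2 (from Ph3PCH3Br, KOtBu, THF), −78 °C → rt
Reagents that add atoms: methyltriphenylphosphonium bromide, C[P+](c1ccccc1)(c1ccccc1)c1ccccc1.[Br-]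
Why: One equivalent of i-Bu2AlH at −78 °C takes one of the two equivalent esters only to the aluminium hemiacetal, which collapses to aldehyde 2 and is trapped in the same flask by Wittig methylenation with a non-stabilised ylide that leaves the second ester alone; both stereocentres are untouched and the trans-disubstituted dioxolane, being the stable arrangement, does not epimerise.

Step 2
Reactants: 3 methyl (4S,5R)-2,2-dimethyl-5-vinyl-1,3-dioxolane-4-carboxylate
Product: 4 (4S,5R)-N-methoxy-N,2,2-trimethyl-5-vinyl-1,3-dioxolane-4-carboxamide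
Conditions: MeNH(OMe)·HCl, i-PrMgCl, THF, −20 → 0 °C
Reagents that add atoms: N,O-dimethylhydroxylamine hydrochloride, CNOC.Cl
Why: Aminolysis of the methyl ester by the chloromagnesium amide of N,O-dimethylhydroxylamine (Weinreb amide formation) is fast at low temperature and leaves the α-alkoxy stereocentre and the vinyl group unchanged.

Step 3
Reactants: 5 (tributylstannyl)methanol; 6 4-methoxybenzyl chloride
Product: 7 tributyl{[(4-methoxybenzyl)oxy]methyl}stannane
Conditions: NaH, Bu4NI (cat.), THF/DMF, 0 °C → rt
Reagents that add atoms: none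
Why: Williamson etherification of the sodium alkoxide of the stannylmethanol with the reactive benzylic chloride gives the (alkoxymethyl)stannane that serves as a protected hydroxymethyl anion source.

Step 4
Reactants: 4 (4S,5R)-N-methoxy-N,2,2-trimethyl-5-vinyl-1,3-dioxolane-4-carboxamide; 7 tributyl{[(4-methoxybenzyl)oxy]methyl}stannane
Product: 9 1-[(4S,5R)-2,2-dimethyl-5-vinyl-1,3-dioxolan-4-yl]-2-[(4-methoxybenzyl)oxy]ethan-1-one, via PMB-oxymethyllithium 8 (not isolated)
Conditions: 7, n-BuLi, THF, −78 °C; then 4, −78 °C; aq. NH4Cl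
Reagents that add atoms: none
Why: Tin–lithium exchange gives the α-alkoxymethyllithium 8, whose addition to the Weinreb amide stops at the chelated tetrahedral adduct and releases the ketone only on quench, so over-addition is avoided (Weinreb ketone synthesis).

Step 5
Reactants: 9 1-[(4S,5R)-2,2-dimethyl-5-vinyl-1,3-dioxolan-4-yl]-2-[(4-methoxybenzyl)oxy]ethan-1-one; 10 methoxyallene
Product: 12 (2S)-2-[(4S,5R)-2,2-dimethyl-5-vinyl-1,3-dioxolan-4-yl]-3-methoxy-1-[(4-methoxybenzyl)oxy]penta-3,4-dien-2-ol, via 1-lithio-1-methoxyallene 11 (not isolated)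
Conditions: 10, n-BuLi, THF, −40 °C; then 9, −78 °C; H2O
Reagents that add atoms: none
Why: 1,2-Addition of the lithiated alkoxyallene to the ketone follows the polar Felkin–Anh model, with the dioxolane C2–O bond antiperiplanar to the incoming nucleophile, which passes the small C2–H; this places the new C1 hydroxyl anti to the C2 oxygen along the chain (cis in the later ring), which is the (1S) configuration.

Step 6
Reactants: 12 (2S)-2-[(4S,5R)-2,2-dimethyl-5-vinyl-1,3-dioxolan-4-yl]-3-methoxy-1-[(4-methoxybenzyl)oxy]penta-3,4-dien-2-ol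
Product: 13 (4S)-4-[(4S,5R)-2,2-dimethyl-5-vinyl-1,3-dioxolan-4-yl]-4-hydroxy-5-[(4-methoxybenzyl)oxy]pent-1-en-3-one
Conditions: 5% aq. H2SO4, THF, 0 °C
Reagents that add atoms: water, O
Why: Acid hydrolysis of the 1-methoxyallene (protonation at the central allene carbon, hydration of the oxocarbenium ion, loss of methanol) unveils the vinyl ketone under conditions too mild to open the trans-dioxolane or cleave the PMB ether, and the product is carried on at once because acyclic vinyl ketones oligomerise.

Step 7
Reactants: 13 (4S)-4-[(4S,5R)-2,2-dimethyl-5-vinyl-1,3-dioxolan-4-yl]-4-hydroxy-5-[(4-methoxybenzyl)oxy]pent-1-en-3-one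
Product: 14 (4R,5S,6S)-6-hydroxy-4,5-(isopropylidenedioxy)-6-{[(4-methoxybenzyl)oxy]methyl}cyclohex-2-en-1-one
Conditions: second-generation Hoveyda–Grubbs catalyst (H2IMes)Cl2Ru=CH(C6H4-2-OiPr) (5 mol %), CH2Cl2 (0.005 M), 40 °C
Reagents that add atoms: none
Why: The catalyst exchanges its benzylidene for the electron-richer, unhindered C3 vinyl group to give a Ru=C4 alkylidene, which undergoes [2+2] cycloaddition with the C=C of the vinyl ketone; cycloreversion of the ruthenacyclobutane forms the C4=C5 bond and expels ethylene, whose loss makes the closure irreversible. The closest known reaction type is ring-closing olefin metathesis of vinyl ketones bearing allylic ethers to 4-oxygenated cyclohex-2-enones, including closures that leave a trans-fused dioxolane on the new ring. The one ring formed, the six-membered carbocycle C1–C6, closes by intramolecular metathesis of an octa-1,7-diene chain, and the cis geometry of the new alkene is imposed by the ring size. No stereocentre is created; C1, C2 and C3 are spectators under the neutral conditions. The step needs cyclisation to outrun intermolecular cross-metathesis of the vinyl ketone and must tolerate the free tertiary C1 hydroxyl: high dilution, initiation at the allylic-ether alkene, the dioxolane that restricts rotation about C2–C3 and keeps the two alkene-bearing arms within reach, and a phosphine-free catalyst that engages electron-poor alkenes secure this.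

Step 8
Reactants: 14 (4R,5S,6S)-6-hydroxy-4,5-(isopropylidenedioxy)-6-{[(4-methoxybenzyl)oxy]methyl}cyclohex-2-en-1-one
Product: 15 (4R,5S,6S)-6-hydroxy-6-(hydroxymethyl)-4,5-(isopropylidenedioxy)cyclohex-2-en-1-one
Conditions: DDQ, CH2Cl2/pH 7 phosphate buffer (10:1), 0 °C → rt
Reagents that add atoms: none
Why: Oxidative cleavage of the electron-rich 4-methoxybenzyl ether by DDQ (hydride abstraction to the benzylic oxocarbenium ion, then hydrolysis) proceeds in wet buffered solvent without affecting the enone, the acetonide or the tertiary alcohol.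

Step 9
Reactants: 15 (4R,5S,6S)-6-hydroxy-6-(hydroxymethyl)-4,5-(isopropylidenedioxy)cyclohex-2-en-1-one; 16 benzoyl chloride
Product: 17 (4R,5S,6S)-6-(benzoyloxymethyl)-6-hydroxy-4,5-(isopropylidenedioxy)cyclohex-2-en-1-one
Conditions: 16 (1.1 equiv), pyridine, CH2Cl2, −20 → 0 °C
Reagents that add atoms: none
Why: Esterification with an acid chloride and pyridine occurs only at the primary C7 hydroxyl, because the tertiary C1 hydroxyl next to the carbonyl is inert without a stronger acyl-transfer catalyst.

Step 10
Reactants: 17 (4R,5S,6S)-6-(benzoyloxymethyl)-6-hydroxy-4,5-(isopropylidenedioxy)cyclohex-2-en-1-one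
Product: 18 [(1S,2S,3R)-1,2,3-trihydroxy-6-oxocyclohex-4-en-1-yl]methyl benzoate
Conditions: TFA/H2O (9:1), 0 °C
Reagents that add atoms: none
Why: Aqueous acid hydrolyses the strained trans-fused isopropylidene acetal quickly, while the benzoate, the enone and the tertiary α-ketol survive short exposure at 0 °C.

Step 11
Reactants: 18 [(1S,2S,3R)-1,2,3-trihydroxy-6-oxocyclohex-4-en-1-yl]methyl benzoate; 16 benzoyl chloride
Product: 19 zeylenone, [(1S,2S,3R)-3-(benzoyloxy)-1,2-dihydroxy-6-oxocyclohex-4-en-1-yl]methyl benzoate
Conditions: 16 (1.05 equiv), pyridine, CH2Cl2, −40 → −20 °C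
Reagents that add atoms: none
Why: With one equivalent of acid chloride at low temperature, regioselective esterification favours the allylic C3 hydroxyl, which has only the sp2 carbon C4 on its open side, over the C2 hydroxyl crowded by the fully substituted C1 and over the unreactive tertiary C1 hydroxyl.

Step 12
Reactants: 19 zeylenone; 20 acetic anhydride
Product: 21 2-O-acetylzeylenone, [(1S,2S,3R)-2-acetoxy-3-(benzoyloxy)-1-hydroxy-6-oxocyclohex-4-en-1-yl]methyl benzoate
Conditions: 20, pyridine, 0 °C → rt
Reagents that add atoms: none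
Why: Acetylation with the anhydride in pyridine esterifies the one remaining secondary hydroxyl at C2, while the tertiary C1 hydroxyl does not react in the absence of DMAP.

Compound list

1 | dimethyl 2,3-O-isopropylidene-D-tartrate, dimethyl (4S,5S)-2,2-dimethyl-1,3-dioxolane-4,5-dicarboxylate | COC(=O)[C@H]1OC(C)(C)O[C@@H]1C(=O)OC | starting material
2 | methyl (4S,5S)-5-formyl-2,2-dimethyl-1,3-dioxolane-4-carboxylate | O=C[C@H]1OC(C)(C)O[C@@H]1C(=O)OC | intermediate
3 | methyl (4S,5R)-2,2-dimethyl-5-vinyl-1,3-dioxolane-4-carboxylate | C=C[C@H]1OC(C)(C)O[C@@H]1C(=O)OC | intermediate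
4 | (4S,5R)-N-methoxy-N,2,2-trimethyl-5-vinyl-1,3-dioxolane-4-carboxamide | C=C[C@H]1OC(C)(C)O[C@@H]1C(=O)N(C)OC | intermediate
5 | (tributylstannyl)methanol | CCCC[Sn](CCCC)(CCCC)CO | starting material
6 | 4-methoxybenzyl chloride | COc1ccc(CCl)cc1 | starting material
7 | tributyl{[(4-methoxybenzyl)oxy]methyl}stannane | CCCC[Sn](CCCC)(CCCC)COCc1ccc(OC)cc1 | intermediate
8 | {[(4-methoxybenzyl)oxy]methyl}lithium | [Li]COCc1ccc(OC)cc1 | intermediate
9 | 1-[(4S,5R)-2,2-dimethyl-5-vinyl-1,3-dioxolan-4-yl]-2-[(4-methoxybenzyl)oxy]ethan-1-one | C=C[C@H]1OC(C)(C)O[C@@H]1C(=O)COCc1ccc(OC)cc1 | intermediate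
10 | methoxyallene (1-methoxypropa-1,2-diene) | COC=C=C | starting material
11 | 1-lithio-1-methoxyallene | [Li]C(OC)=C=C | intermediate
12 | (2S)-2-[(4S,5R)-2,2-dimethyl-5-vinyl-1,3-dioxolan-4-yl]-3-methoxy-1-[(4-methoxybenzyl)oxy]penta-3,4-dien-2-ol | C=C[C@H]1OC(C)(C)O[C@@H]1[C@@](O)(COCc1ccc(OC)cc1)C(OC)=C=C | intermediate
13 | (4S)-4-[(4S,5R)-2,2-dimethyl-5-vinyl-1,3-dioxolan-4-yl]-4-hydroxy-5-[(4-methoxybenzyl)oxy]pent-1-en-3-one (metathesis precursor) | C=C[C@H]1OC(C)(C)O[C@@H]1[C@@](O)(COCc1ccc(OC)cc1)C(=O)C=C | intermediate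
14 | (4R,5S,6S)-6-hydroxy-4,5-(isopropylidenedioxy)-6-{[(4-methoxybenzyl)oxy]methyl}cyclohex-2-en-1-one (metathesis product, trans-fused acetonide) | O=C1C=C[C@H]2OC(C)(C)O[C@@H]2[C@@]1(O)COCc1ccc(OC)cc1 | intermediate
15 | (4R,5S,6S)-6-hydroxy-6-(hydroxymethyl)-4,5-(isopropylidenedioxy)cyclohex-2-en-1-one | O=C1C=C[C@H]2OC(C)(C)O[C@@H]2[C@@]1(O)CO | intermediate
16 | benzoyl chloride | O=C(Cl)c1ccccc1 | starting material
17 | (4R,5S,6S)-6-(benzoyloxymethyl)-6-hydroxy-4,5-(isopropylidenedioxy)cyclohex-2-en-1-one | O=C1C=C[C@H]2OC(C)(C)O[C@@H]2[C@@]1(O)COC(=O)c1ccccc1 | intermediate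
18 | [(1S,2S,3R)-1,2,3-trihydroxy-6-oxocyclohex-4-en-1-yl]methyl benzoate | O[C@H]1[C@H](O)C=CC(=O)[C@]1(O)COC(=O)c1ccccc1 | intermediate
19 | zeylenone, [(1S,2S,3R)-3-(benzoyloxy)-1,2-dihydroxy-6-oxocyclohex-4-en-1-yl]methyl benzoate | O[C@H]1[C@H](OC(=O)c2ccccc2)C=CC(=O)[C@]1(O)COC(=O)c1ccccc1 | intermediate
20 | acetic anhydride | CC(=O)OC(C)=O | starting material
21 | 2-O-acetylzeylenone, [(1S,2S,3R)-2-acetoxy-3-(benzoyloxy)-1-hydroxy-6-oxocyclohex-4-en-1-yl]methyl benzoate | CC(=O)O[C@H]1[C@H](OC(=O)c2ccccc2)C=CC(=O)[C@]1(O)COC(=O)c1ccccc1 | target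

Total step count: 12. Longest linear sequence: 11 steps (steps 1, 2 and 4–12 from 1); step 3 is a one-step side branch to stannane 7.

Steps most likely to fail

Step 7 (ring-closing metathesis). The electron-poor vinyl ketone may be engaged too slowly, so that intermolecular cross-metathesis and oligomerisation, or catalyst deactivation by chelation to the α-hydroxy ketone, compete with ring closure. The fallback sets out from 13 and comes back at 14, keeping the same C4=C5 disconnection but closing the ring at the alcohol oxidation level. 1,2-Reduction of the enone carbonyl of 13 with NaBH4 and CeCl3·7H2O in MeOH at −78 °C (Luche reduction) should give the bis-allylic dienediol F1 as both C6 epimers, which is inconsequential. Its two electron-rich allylic alkenes should close readily with second-generation Grubbs catalyst (H2IMes)(PCy3)Cl2Ru=CHPh in CH2Cl2 at 40 °C to the cyclohexenediol F2. MnO2 in CH2Cl2 then oxidises only the secondary allylic C6 hydroxyl and returns enone 14.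

Step 11 (benzoylation at C3). Discrimination between the two secondary hydroxyls may be incomplete, leading to acylation at C2, double acylation or acyl migration. The fallback sets out from 17 and comes back at 19, replacing kinetic regioselection by protecting-group position. Acid-catalysed equilibration of 17 (TsOH cat., acetone with a little 2,2-dimethoxypropane, rt) should move the isopropylidene group from the strained trans-fused C2/C3 position onto the cis-related C1/C2 diol. This gives the cis-fused 1,2-O-isopropylidene isomer F3, in which only the C3 hydroxyl is free. Exhaustive benzoylation (16, pyridine, DMAP cat.) gives the 3-O-benzoyl acetonide F4, and TFA/H2O removes the acetonide to give zeylenone 19.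

Step 1 (desymmetrising reduction–olefination). Partial reduction of two equivalent esters may proceed statistically, with over-reduction and double olefination on one side and unreacted diester on the other. The fallback sets out from 1 and comes back at 2, differentiating the two esters stepwise. Monosaponification of 1 with one equivalent of KOH in MeOH gives the half-ester acid F5. Chemoselective reduction of the carboxylic acid with BH3·SMe2 in THF gives the hydroxy ester F6. Swern oxidation ((COCl)2, DMSO, Et3N, −78 °C) then gives aldehyde 2, which is methylenated as in step 1 to give 3.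

Further compounds

F1 | step 7 | C6 carbinol of 13 (both C6 epimers; C1, C2, C3 as in 13): 4-[(4S,5R)-2,2-dimethyl-5-vinyl-1,3-dioxolan-4-yl]-5-[(4-methoxybenzyl)oxy]pent-1-ene-3,4-diol | C=C[C@H]1OC(C)(C)O[C@@H]1[C@@](O)(COCc1ccc(OC)cc1)C(O)C=C
F2 | step 7 | allylic alcohol corresponding to enone 14 (C6 carbinol, both epimers; C1, C2, C3 as in 14) | OC1C=C[C@H]2OC(C)(C)O[C@@H]2[C@@]1(O)COCc1ccc(OC)cc1
F3 | step 11 | 1,2-O-isopropylidene isomer of 17: cis-fused C1/C2 acetonide, free C3 hydroxyl, C7 benzoate, (1S,2S,3R) | CC1(C)O[C@H]2[C@H](O)C=CC(=O)[C@]2(O1)COC(=O)c1ccccc1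
F4 | step 11 | 3-O-benzoyl derivative of F3 (1,2-O-isopropylidenezeylenone) | CC1(C)O[C@H]2[C@H](OC(=O)c3ccccc3)C=CC(=O)[C@]2(O1)COC(=O)c1ccccc1
F5 | step 1 | (4S,5S)-5-(methoxycarbonyl)-2,2-dimethyl-1,3-dioxolane-4-carboxylic acid | COC(=O)[C@H]1OC(C)(C)O[C@@H]1C(=O)O
F6 | step 1 | methyl (4S,5R)-5-(hydroxymethyl)-2,2-dimethyl-1,3-dioxolane-4-carboxylate | COC(=O)[C@H]1OC(C)(C)O[C@@H]1CO
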